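The target is cut at the two tertiary C8–O bonds of ring B, one in each labdane half. C8 carries both the hydroxyl and the C17 methyl, so each carbinol is the Markovnikov hydrate of an exocyclic C8=C17 methylene, an alkene class distinct from the trisubstituted C13=C14 allylic-ester alkenes. A single twofold radical hydration (cobalt hydride H-atom transfer to C17, O2 capture at C8 from the α face opposite the axial C10 methyl) installs both alcohols and both C8 stereocentres on the fully assembled diester. The precursor is bis[(13E)-labda-8(17),13-dien-15-yl] malonate, made from two molecules of (E)-copalol, itself built from manool with the 13E geometry fixed by alkyne carboalumination.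

Key step: step 5

Assumption: natural (+)-manool (5S,9S,10S,13R) is taken as the commercial chiral-pool source of C5, C9 and C10; its vinyl group and C13 stereocentre are sacrificed. Each half of the target reads as (5S,8R,9R,10S),13E, that is 8α-OH/8β-CH3 on the normal labdane skeleton, which agrees with the hydration substrate and with manool, so no structure needs correcting.

Design remark: the 13E geometry is built stereospecifically by syn-carbometalation of a terminal alkyne. An allylic transposition would give E/Z mixtures, and any 13Z alcohol would be carried into E,Z and Z,Z diesters at the esterification.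

Step 1
Reactants: 1 (+)-manool, (13R)-labda-8(17),14-dien-13-ol
Product: 2 14,15-dinorlabd-8(17)-en-13-one
Conditions: KMnO4 (ca. 4 equiv, portionwise), acetone/H2O, 0 °C to rt
Reagents that add atoms: none
Why: Permanganate oxidative cleavage of the vinyl carbinol (dihydroxylation of the unhindered monosubstituted C14=C15 alkene, then glycol and α-hydroxy acid cleavage) should excise C14 and C15 and leave the C13 methyl ketone, while the more hindered exocyclic C8=C17 alkene next to C9 and quaternary C10 should react more slowly and no ring stereocentre is touched.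

Step 2
Reactants: 2 14,15-dinorlabd-8(17)-en-13-one
Product: 4 (1S,4aS,8aS)-1-(but-3-yn-1-yl)-5,5,8a-trimethyl-2-methylidenedecahydronaphthalene, via enol diethyl phosphate 3 (not isolated)
Conditions: LiN(iPr)2 (1.05 equiv), THF, −78 °C; ClP(O)(OEt)2, −78 °C to rt; then LiN(iPr)2 (2.3 equiv), −78 °C to rt; aq. NH4Cl
Reagents that add atoms: none
Why: Kinetic enolisation of the methyl ketone at the methyl group, O-phosphorylation and amide-base β-elimination of diethyl phosphate from the terminal enol phosphate (methyl ketone to terminal alkyne conversion) should give the terminal alkyne without touching the ring stereocentres or the exocyclic alkene.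

Step 3
Reactants: 4 (1S,4aS,8aS)-1-(but-3-yn-1-yl)-5,5,8a-trimethyl-2-methylidenedecahydronaphthalene
Product: 7 (13E)-labda-8(17),13-dien-15-ol [(+)-(E)-copalol], via alkenyldimethylalane 5 (not isolated), via lithium alkenylbutyldimethylaluminate 6 (not isolated)
Conditions: Me3Al (2.5 equiv), Cp2ZrCl2 (0.25 equiv), CH2Cl2, 0 °C to rt; evaporate, hexane/THF; n-BuLi, 0 °C; (CH2O)n, rt; H2O
Reagents that add atoms: trimethylaluminium C[Al](C)C; paraformaldehyde (reacting as formaldehyde) C=O
Why: The zirconium-catalysed Negishi carboalumination adds CH3 and Al syn across the terminal alkyne with the methyl on the internal carbon, and hydroxymethylation of the derived alanate with formaldehyde goes with retention at the alkenyl carbon, so only the 13E allylic alcohol should form, the 1,1-disubstituted C8=C17 alkene being inert to Me3Al/Cp2ZrCl2.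

Step 4
Reactants: 7 (13E)-labda-8(17),13-dien-15-ol (two equivalents); 8 malonyl dichloride
Product: 9 bis[(13E)-labda-8(17),13-dien-15-yl] malonate
Conditions: 8 (0.5 equiv, slow addition), pyridine, CH2Cl2, 0 °C to rt
Reagents that add atoms: none
Why: Twofold O-acylation of the primary allylic alcohol by the bis(acid chloride) with pyridine as acid scavenger (acid chloride esterification) should give the symmetric diester without affecting either alkene class or the allylic C–O bonds.

Step 5
Reactants: 9 bis[(13E)-labda-8(17),13-dien-15-yl] malonate
Product: 11 bis[(13E)-8α-hydroxylabd-13-en-15-yl] malonate (target), via bis(8α-hydroperoxide) 10 (not isolated)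
Conditions: Co(acac)2 (0.2 equiv), PhSiH3 (2.5–3 equiv, portionwise), O2 (1 atm), THF, 0 °C to rt; then PPh3 (3 equiv), rt
Reagents that add atoms: dioxygen O=O
Why: A trivalent cobalt hydride, formed from Co(acac)2, O2 and PhSiH3, delivers a hydrogen atom to the terminal C17 of each exocyclic alkene, the tertiary C8 radicals combine with O2, and the peroxy intermediates are reduced by PPh3, so both C8–O bonds form in one flask. The closest known reaction type is the Mukaiyama hydration of 1,1-disubstituted alkenes with a cobalt diketonate, a silane and oxygen, used here at two remote and independent sites. No ring is closed. Each new stereocentre (C8 and C8′) is set by the substrate: the axial β trajectory at the planar C8 radical of the trans-decalin is blocked by the syn-axial C10 methyl, so O2 should enter along the equatorial α direction and leave the C17 methyl β, giving 8R in both halves. The step needs chemoselectivity for C8=C17 over C13=C14, which rests on faster hydrogen-atom transfer to an unhindered terminal CH2 than to the internal C14 of a trisubstituted alkene deactivated by its allylic acyloxy group, supported by a limited silane charge and low temperature. The neutral conditions should leave the malonate esters, the malonate CH2 and the allylic C–O bonds intact.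

Compound list
1 | (+)-manool, (13R)-labda-8(17),14-dien-13-ol | C=C[C@](C)(O)CC[C@@H]1[C@@]2(C)CCCC(C)(C)[C@@H]2CCC1=C | starting material
2 | 14,15-dinorlabd-8(17)-en-13-one, 4-[(1S,4aS,8aS)-5,5,8a-trimethyl-2-methylidenedecahydronaphthalen-1-yl]butan-2-one | CC(=O)CC[C@@H]1[C@@]2(C)CCCC(C)(C)[C@@H]2CCC1=C | intermediate
3 | diethyl 4-[(1S,4aS,8aS)-5,5,8a-trimethyl-2-methylidenedecahydronaphthalen-1-yl]but-1-en-2-yl phosphate (terminal enol phosphate of 2, not isolated) | C=C(CC[C@@H]1[C@@]2(C)CCCC(C)(C)[C@@H]2CCC1=C)OP(=O)(OCC)OCC | intermediate
4 | (1S,4aS,8aS)-1-(but-3-yn-1-yl)-5,5,8a-trimethyl-2-methylidenedecahydronaphthalene | C#CCC[C@@H]1[C@@]2(C)CCCC(C)(C)[C@@H]2CCC1=C | intermediate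
5 | dimethyl[(1E)-2-methyl-4-[(1S,4aS,8aS)-5,5,8a-trimethyl-2-methylidenedecahydronaphthalen-1-yl]but-1-en-1-yl]alane (not isolated) | C/C(=C\[Al](C)C)CC[C@@H]1[C@@]2(C)CCCC(C)(C)[C@@H]2CCC1=C | intermediate
6 | lithium butyl(dimethyl)[(1E)-2-methyl-4-[(1S,4aS,8aS)-5,5,8a-trimethyl-2-methylidenedecahydronaphthalen-1-yl]but-1-en-1-yl]aluminate (not isolated) | [Li+].C/C(=C\[Al-](C)(C)CCCC)CC[C@@H]1[C@@]2(C)CCCC(C)(C)[C@@H]2CCC1=C | intermediate
7 | (13E)-labda-8(17),13-dien-15-ol, (+)-(E)-copalol | C/C(=C\CO)CC[C@@H]1[C@@]2(C)CCCC(C)(C)[C@@H]2CCC1=C | intermediate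
8 | malonyl dichloride | O=C(Cl)CC(=O)Cl | starting material
9 | bis[(13E)-labda-8(17),13-dien-15-yl] malonate | C/C(=C\COC(=O)CC(=O)OC/C=C(\C)CC[C@@H]1[C@@]2(C)CCCC(C)(C)[C@@H]2CCC1=C)CC[C@@H]1[C@@]2(C)CCCC(C)(C)[C@@H]2CCC1=C | intermediate
10 | bis[(13E)-8α-hydroperoxylabd-13-en-15-yl] malonate (not isolated) | C/C(=C\COC(=O)CC(=O)OC/C=C(\C)CC[C@@H]1[C@@]2(C)CCCC(C)(C)[C@@H]2CC[C@@]1(C)OO)CC[C@@H]1[C@@]2(C)CCCC(C)(C)[C@@H]2CC[C@@]1(C)OO | intermediate
11 | bis[(13E)-8α-hydroxylabd-13-en-15-yl] malonate, CNP0254645.1 | C/C(=C\COC(=O)CC(=O)OC/C=C(\C)CC[C@@H]1[C@@]2(C)CCCC(C)(C)[C@@H]2CC[C@@]1(C)O)CC[C@@H]1[C@@]2(C)CCCC(C)(C)[C@@H]2CC[C@@]1(C)O | target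

Total step count: 5. Longest linear sequence: 5 steps (1 → 2 → 4 → 7 → 9 → 11); malonyl dichloride 8 enters at step 4.

Steps most likely to fail

Step 5 (key step). The hydration may stall after one of the two alkenes has reacted. Hydrogen-atom transfer may also reach the C13=C14 alkenes, or oxygen capture may be imperfectly α-selective at one of the two C8 radicals, and at two sites that multiplies into diastereomer mixtures. The fallback sets out from alcohol 7 and hydrates ionically before the halves are joined. Oxymercuration with Hg(OAc)2 in THF/H2O should engage the more reactive 1,1-disubstituted alkene, with water attacking C8 from the α face, and give the organomercurial (13E)-17-(acetoxymercurio)labd-13-ene-8α,15-diol F1. Demercuration with NaBH4 in aqueous NaOH should then give (13E)-labd-13-ene-8α,15-diol F2, which can be purified as a single monomeric diastereomer. Acylation of its primary allylic hydroxyl with malonyl dichloride 8 and pyridine in CH2Cl2 (the hindered tertiary 8α-hydroxyl should not react) comes back to the route at target 11.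

Step 2. Enolisation may take place partly toward C12, leading to the internal enol phosphate and then to allene or internal alkyne, and the excess amide base may isomerise the terminal alkyne. The fallback sets out from ketone 2. Horner–Wadsworth–Emmons olefination with triethyl phosphonoacetate and NaH in THF should give ethyl (13E)-labda-8(17),13-dien-15-oate F3, from which the minor 13Z ester is removed by chromatography at the monomer stage. Reduction with iBu2AlH in CH2Cl2 at −78 °C then comes back to the route at alcohol 7, bypassing steps 2 and 3.

Step 1. The oxidant may attack the exocyclic C8=C17 alkene as well, or the cleavage may stop short of the ketone. The fallback sets out from manool 1 and keeps all twenty carbons. Acetylation of the tertiary alcohol (Ac2O, DMAP, Et3N) should give (13R)-labda-8(17),14-dien-13-yl acetate F4. A [3,3] allylic transposition catalysed by the divalent palladium complex PdCl2(MeCN)2 in THF should then give (13E)-labda-8(17),13-dien-15-yl acetate F5 together with its 13Z isomer, which has to be removed on AgNO3-impregnated silica. Methanolysis with K2CO3 in MeOH comes back to the route at alcohol 7, bypassing steps 1 to 3.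

Further compounds
F1 | step 5 | (13E)-17-(acetoxymercurio)labd-13-ene-8α,15-diol | C/C(=C\CO)CC[C@@H]1[C@@]2(C)CCCC(C)(C)[C@@H]2CC[C@@]1(C[Hg]OC(C)=O)O
F2 | step 5 | (13E)-labd-13-ene-8α,15-diol | C/C(=C\CO)CC[C@@H]1[C@@]2(C)CCCC(C)(C)[C@@H]2CC[C@@]1(C)O
F3 | step 2 | ethyl (13E)-labda-8(17),13-dien-15-oate | CCOC(=O)/C=C(\C)CC[C@@H]1[C@@]2(C)CCCC(C)(C)[C@@H]2CCC1=C
F4 | step 1 | (13R)-labda-8(17),14-dien-13-yl acetate (manool acetate) | C=C[C@](C)(OC(C)=O)CC[C@@H]1[C@@]2(C)CCCC(C)(C)[C@@H]2CCC1=C
F5 | step 1 | (13E)-labda-8(17),13-dien-15-yl acetate | CC(=O)OC/C=C(\C)CC[C@@H]1[C@@]2(C)CCCC(C)(C)[C@@H]2CCC1=C
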